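The readings are calculated with made-up constants, and the scatter is random.

Keep your balance on Z, the limiting reagent, charged in smaller amount than X.

| flask | X | Z | remark | time |
|---|---|---|---|---|
| south-west | 0.30 M | 0.5 mol% | run made earlier |  |
| south | 0.30 M | 0.75 mol% | run made earlier |  |
| north | 0.15 M | 1 mol% | run made earlier |  |
| flask | 0.30 M | 1 mol% |  | 3.0 min |

| run | time / min | Q / % | X / % |
|---|---|---|---|
| south-west | 0.500 | 0 | 99.7 |
| south-west | 1.00 | 1.6 | 98.0 |
| south-west | 1.50 | 2.7 | 96.6 |
| south-west | 2.00 | 4.4 | 95.6 |
| south-west | 2.50 | 5.3 | 94.1 |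
| south-west | 3.00 | 5.9 | 93.0 |
| south | 0.200 | 0 | 98.3 |
| south | 0.667 | 0.1 | 99.9 |
| south | 1.00 | 1.1 | 97.7 |
| south | 1.50 | 2.8 | 96.7 |
| south | 2.50 | 7.5 | 93.4 |
| south | 3.00 | 10.4 | 89.3 |
| north | 0.667 | 0 | 100.1 |
| north | 1.33 | 1.1 | 99.7 |
| north | 2.00 | 0.8 | 97.3 |
| north | 2.50 | 4.6 | 98.3 |
| north | 3.00 | 4.7 | 98.0 |

(readings scatter by 1 percentage point)

- average number of monomer units in a chain (chains begun, living or dead) at 3.0 min
- part of the X that has reacted at 3.0 min

- the average divides the monomer in chains by the number of chains begun, living and dead together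
- what was read earlier has a scatter of 1 percentage point, one standard deviation
- the earlier runs do not show the number of chains; that part of a forecast is a guess

Read the recipes row against row. South-west and north charge the same [Z], 1.50 mM, and at 3.00 min they read Q of 5.9% and 4.7%. The south run, with more Z, reads 10.4%. The flask charges twice the Z of south-west, so expect more conversion there, though the runs do not count chains.

For that, use the balance: Z charged equals Z left, plus Z that has begun a chain, plus Z lost otherwise. Taking one Z per chain begun, my own reckoning uses R, which is 100 in the flask: the X charged per Z charged. With f the share of charged Z that has begun a chain, dp = c R / f, and f of one gives the floor, c R.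

The forecast gives c 15.5% and dp 25, expecting “fewer chains and a higher dp”. In my terms, that is a floor of 15.5 and f of 62.0%.

The flask gives c 13.7% and dp 49.8.

    X + Z → D + Q (k = 0.00630 M⁻¹ s⁻¹)
    X + D → Q + D, rate k2*[D]*[X] (k = 1.80 M⁻¹ s⁻¹)
    Z + Q → E (k = 0.00990 M⁻¹ s⁻¹)

The flask's floor is 13.7, so its f is 27.5%, and this share is where forecast and flask part. At 2.03 min, the turning of X into Q uses X 73 times as fast as the turning of X + Z into D + Q. At 3.00 min, 70% of the flask's Z is left. In the neighbour flask with 1.2 M of X, the loading is held, so R stays 100 and c of 76.3% gives a floor of 76.3. Its D of 0.00618 M makes f 51.5%, so the rule gives 148, and the computed dp is 147.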